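**Retrosynthetic overview**
- The target N-oxide comes from N-oxidation of the side-chain tertiary amine. The CH2NMe2 group comes from a Mannich reaction with Eschenmoser's salt at C3 of 2,5,6-tribromo-1-methylindole.
- The strategy rests on C2 of the pyrrole ring, which carries both N1 and a bromine. C2 is therefore the CBr2 carbon of a 2-(2,2-dibromovinyl)aniline, and disconnecting N1–C2 gives 4,5-dibromo-2-(2,2-dibromovinyl)-N-methylaniline.
- In the forward direction, a copper-catalysed intramolecular N-vinylation exchanges one vinylic bromine for N1 and leaves the other on C2.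
- The precursor comes from mono-N-methylation of the primary aniline, nitro reduction, Ramirez dibromoolefination of 4,5-dibromo-2-nitrobenzaldehyde, and nitration of 3,4-dibromobenzaldehyde.
- Ring order: the benzene ring is bought with both aryl bromines in place; the pyrrole ring is the only ring formed (step 5).

Key step: step 5

Remark: the target has no stereocentre, so no stereocontrol is needed; the N-oxide is the zwitterionic amine oxide of the side-chain dimethylamino group.

**Route**

Step 1
Reactants: 1 3,4-dibromobenzaldehyde
Product: 2 4,5-dibromo-2-nitrobenzaldehyde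
Conditions: fuming HNO3, conc. H2SO4, 0 °C to rt; recrystallisation
Reagents that add atoms: nitric acid, O[N+](=O)[O-]
Why: Electrophilic aromatic nitration should go mainly to C6, which is para to the C3 bromine and ortho to the formyl group, as is usual for 3-halo- and 3,4-dihalobenzaldehydes; the minor isomer nitrated meta to the formyl group would be removed by crystallisation.

Step 2
Reactants: 2 4,5-dibromo-2-nitrobenzaldehyde; 3 carbon tetrabromide
Product: 4 1,2-dibromo-4-(2,2-dibromovinyl)-5-nitrobenzene
Conditions: PPh3, CH2Cl2, 0 °C
Reagents that add atoms: none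
Why: Ramirez dibromoolefination (first stage of the Corey–Fuchs sequence): the ylide Ph3P=CBr2 formed from CBr4 and PPh3 should undergo a Wittig reaction with the electron-poor aldehyde, while the nitro group and the aryl bromides are inert.

Step 3
Reactants: 4 1,2-dibromo-4-(2,2-dibromovinyl)-5-nitrobenzene
Product: 5 4,5-dibromo-2-(2,2-dibromovinyl)aniline
Conditions: SnCl2·2H2O, EtOH, 75 °C; basic work-up
Reagents that add atoms: none
Why: Chemoselective nitro reduction by divalent tin (SnCl2) should leave the aryl and vinylic C–Br bonds and the alkene untouched, which catalytic hydrogenation would not.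

Step 4
Reactants: 5 4,5-dibromo-2-(2,2-dibromovinyl)aniline
Product: 7 4,5-dibromo-2-(2,2-dibromovinyl)-N-methylaniline, via 4,5-dibromo-2-(2,2-dibromovinyl)-N-(methoxymethyl)aniline 6 (not isolated)
Conditions: (CH2O)n, NaOMe, MeOH, rt; then NaBH4, 0 °C to rt
Reagents that add atoms: formaldehyde (from paraformaldehyde), C=O; methanol, CO (methoxy group of intermediate 6 only, lost again on reduction)
Why: Reductive mono-N-methylation: under methoxide the aniline adds once to formaldehyde and is held as the N,O-acetal 6, which NaBH4 should reduce through the imine to the secondary N-methylamine, avoiding the double alkylation of a direct methylation; borohydride does not touch the dibromoalkene.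

Step 5
Reactants: 7 4,5-dibromo-2-(2,2-dibromovinyl)-N-methylaniline
Product: 8 2,5,6-tribromo-1-methyl-1H-indole
Conditions: CuI (10 mol %), 1,10-phenanthroline (20 mol %), K3PO4, toluene, 90 °C, Ar
Reagents that add atoms: none
Why: Intramolecular Ullmann-type N-vinylation: the monovalent copper amide formed from CuI/phenanthroline, K3PO4 and the N-methylaniline nitrogen should insert into a C–Br bond of the neighbouring CBr2 carbon, and C–N reductive elimination then forms N1–C2 with the second bromine left on C2. The closest known reaction type is the copper-catalysed (also palladium-catalysed or base-mediated) cyclisation of 2-(2,2-dibromovinyl)anilines to 2-bromoindoles. The pyrrole ring closes in a formally 5-endo mode at an sp2 carbon, which is allowed here because the bond is made by reductive elimination from a six-membered cupracycle (Cu, N1, C7a, C3a, C3, C2) and not by direct in-plane attack. No stereocentre is formed. The step needs one vinylic C–Br to react in preference to the other vinylic and the two aryl C–Br bonds: the ortho arrangement holds nitrogen next to the CBr2 carbon, a gem-dibromoalkene undergoes oxidative addition more readily than an aryl bromide, and neither aryl bromide can be reached by the nitrogen intramolecularly. After ring closure the nitrogen lone pair belongs to the aromatic indole and the C2 bromide is an electron-rich heteroaryl bromide, so the reaction should stop at monosubstitution.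

Step 6
Reactants: 8 2,5,6-tribromo-1-methyl-1H-indole
Product: 9 1-(2,5,6-tribromo-1-methyl-1H-indol-3-yl)-N,N-dimethylmethanamine
Conditions: Me2N+=CH2 I− (Eschenmoser's salt), MeCN, rt to 50 °C; then aq. NaOH
Reagents that add atoms: Eschenmoser's salt (N,N-dimethylmethyleneiminium iodide), C=[N+](C)C.[I-]
Why: Mannich-type electrophilic substitution at C3, the only unsubstituted and the most nucleophilic pyrrole carbon; the preformed iminium ion should be electrophilic enough for the bromine-deactivated indole under neutral conditions that leave the C2–Br bond alone.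

Step 7
Reactants: 9 1-(2,5,6-tribromo-1-methyl-1H-indol-3-yl)-N,N-dimethylmethanamine
Product: 10 1-(2,5,6-tribromo-1-methyl-1H-indol-3-yl)-N,N-dimethylmethanamine N-oxide
Conditions: mCPBA (1.0 equiv), CH2Cl2, 0 °C; filtration through basic Al2O3
Reagents that add atoms: mCPBA (3-chloroperoxybenzoic acid), OOC(=O)c1cccc(Cl)c1
Why: Peracid N-oxidation of a tertiary aliphatic amine; the sp3 nitrogen is far more nucleophilic than the tribrominated indole π-system, so one equivalent at 0 °C should oxidise nitrogen only, and no stereocentre arises because nitrogen carries two identical methyl groups.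

**Compound list**
1 | 3,4-dibromobenzaldehyde | O=Cc1ccc(Br)c(Br)c1 | starting material
2 | 4,5-dibromo-2-nitrobenzaldehyde | O=Cc1cc(Br)c(Br)cc1[N+](=O)[O-] | intermediate
3 | carbon tetrabromide | BrC(Br)(Br)Br | starting material
4 | 1,2-dibromo-4-(2,2-dibromovinyl)-5-nitrobenzene | O=[N+]([O-])c1cc(Br)c(Br)cc1C=C(Br)Br | intermediate
5 | 4,5-dibromo-2-(2,2-dibromovinyl)aniline | Nc1cc(Br)c(Br)cc1C=C(Br)Br | intermediate
6 | 4,5-dibromo-2-(2,2-dibromovinyl)-N-(methoxymethyl)aniline | COCNc1cc(Br)c(Br)cc1C=C(Br)Br | intermediate (not isolated)
7 | 4,5-dibromo-2-(2,2-dibromovinyl)-N-methylaniline | CNc1cc(Br)c(Br)cc1C=C(Br)Br | intermediate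
8 | 2,5,6-tribromo-1-methyl-1H-indole | Cn1c(Br)cc2cc(Br)c(Br)cc21 | intermediate
9 | 1-(2,5,6-tribromo-1-methyl-1H-indol-3-yl)-N,N-dimethylmethanamine | CN(C)Cc1c(Br)n(C)c2cc(Br)c(Br)cc12 | intermediate
10 | 1-(2,5,6-tribromo-1-methyl-1H-indol-3-yl)-N,N-dimethylmethanamine N-oxide | Cn1c(Br)c(C[N+](C)(C)[O-])c2cc(Br)c(Br)cc21 | target

Total step count: 7 steps.
Longest linear sequence: 7 steps (1 to 10).

**Steps most likely to fail**

Step 5. The weakly acidic secondary N-alkylaniline may couple sluggishly, so that loss of HBr from the dibromoalkene or copper insertion into the aryl C–Br bonds with oligomerisation competes with ring closure. The fallback sets out from compound 5 and closes the ring on an acidic sulfonamide nitrogen, introducing the N-methyl group only after the indole exists. Compound 5 would be mesylated (MsCl, pyridine, CH2Cl2, 0 °C) to N-[4,5-dibromo-2-(2,2-dibromovinyl)phenyl]methanesulfonamide F1. Its anion should cyclise with K3PO4 and catalytic CuI in toluene at 110 °C, the variant of this ring closure established for N-sulfonyl substrates, to 2,5,6-tribromo-1-(methylsulfonyl)-1H-indole F2. Fluoride-induced removal of the sulfonyl group (Bu4NF, THF, reflux) should give 2,5,6-tribromo-1H-indole F3, and N-methylation (NaH, MeI, DMF, 0 °C) comes back to the route at compound 8.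

Step 1. Nitration may show poor regioselectivity, with attack meta to the formyl group (ortho to the C4 bromine) competing with attack at C6, together with some oxidation of the aldehyde. The fallback does not set out from a numbered compound: it replaces compound 1 by commercial 3,4-dibromotoluene F4, in which the methyl group (ortho) and the C3 bromine (para) direct to the same carbon. Nitration (HNO3, H2SO4, 0 °C) should give 1,2-dibromo-4-methyl-5-nitrobenzene F5. Condensation of its acidified methyl group with N,N-dimethylformamide dimethyl acetal (DMF, 110 °C) should give (E)-2-(4,5-dibromo-2-nitrophenyl)-N,N-dimethylethen-1-amine F6. Oxidative cleavage of the enamine double bond (NaIO4, THF/H2O, rt) comes back to the route at compound 2.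

Step 4. The hindered, electron-poor aniline may condense incompletely with formaldehyde, some N,N-dimethylation may occur, and methoxide may slowly remove HBr from the dibromoalkene. The fallback sets out from compound 5 and methylates an acidic amide N–H, which can react only once. Acylation (trifluoroacetic anhydride, pyridine, CH2Cl2, 0 °C) should give N-[4,5-dibromo-2-(2,2-dibromovinyl)phenyl]-2,2,2-trifluoroacetamide F7. Methylation (MeI, K2CO3, acetone, rt) should give N-[4,5-dibromo-2-(2,2-dibromovinyl)phenyl]-2,2,2-trifluoro-N-methylacetamide F8. Mild solvolysis of the trifluoroacetyl group (K2CO3, MeOH/H2O, rt) comes back to the route at compound 7.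

**Further compounds**
F1 | step 5 | N-[4,5-dibromo-2-(2,2-dibromovinyl)phenyl]methanesulfonamide | CS(=O)(=O)Nc1cc(Br)c(Br)cc1C=C(Br)Br
F2 | step 5 | 2,5,6-tribromo-1-(methylsulfonyl)-1H-indole | CS(=O)(=O)n1c(Br)cc2cc(Br)c(Br)cc21
F3 | step 5 | 2,5,6-tribromo-1H-indole | Brc1cc2cc(Br)c(Br)cc2[nH]1
F4 | step 1 | 3,4-dibromotoluene | Cc1ccc(Br)c(Br)c1
F5 | step 1 | 1,2-dibromo-4-methyl-5-nitrobenzene | Cc1cc(Br)c(Br)cc1[N+](=O)[O-]
F6 | step 1 | (E)-2-(4,5-dibromo-2-nitrophenyl)-N,N-dimethylethen-1-amine | CN(C)/C=C/c1cc(Br)c(Br)cc1[N+](=O)[O-]
F7 | step 4 | N-[4,5-dibromo-2-(2,2-dibromovinyl)phenyl]-2,2,2-trifluoroacetamide | O=C(Nc1cc(Br)c(Br)cc1C=C(Br)Br)C(F)(F)F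
F8 | step 4 | N-[4,5-dibromo-2-(2,2-dibromovinyl)phenyl]-2,2,2-trifluoro-N-methylacetamide | CN(C(=O)C(F)(F)F)c1cc(Br)c(Br)cc1C=C(Br)Br
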